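## Retrosynthetic overview

1. Target ⇐ its ring-A aryl triflate by hydrolysis (ring A = the hydroxydimethoxyphenyl ring on C2, ring B = the trimethoxyphenyl ring on C5, oxolane locants of the target); the triflate is both phenol protection and an electronic switch.
2. Oxolane ring, closed last: C5–O bond from a 1,4-diol by ionising only the ring-B benzylic carbinol; the ring-A carbinol oxygen closes the ring (retention at C2, C5 set).
3. 1,4-Diol ⇐ γ-lactol + 3,4,5-trimethoxyphenylmagnesium bromide (C5–aryl bond); the lactol is a temporary ring, formed first and opened again here.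
4. γ-Lactol ⇐ syn homoallylic alcohol + CO/H2 (C4–C5 bond by directed branched hydroformylation; C4 set by equilibration).
5. Homoallylic alcohol ⇐ triflated aldehyde + (Z)-crotylboronate (C2–C3 bond, C2 and C3 set together) ⇐ 3-hydroxy-4,5-dimethoxybenzaldehyde.

Assumption: 3-hydroxy-4,5-dimethoxybenzaldehyde, cis-crotylboronic acid pinacol ester and 3,4,5-trimethoxyphenylmagnesium bromide (THF solution) are bought as catalogue items.

## Route

Step 1
Reactants: 1 3-hydroxy-4,5-dimethoxybenzaldehyde
Product: 2 5-formyl-2,3-dimethoxyphenyl trifluoromethanesulfonate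
Conditions: (CF3SO2)2O (1.2 equiv), 30% aq. K3PO4, toluene, 0 °C → rt
Reagents that add atoms: trifluoromethanesulfonic anhydride, O=S(=O)(OS(=O)(=O)C(F)(F)F)C(F)(F)F
Why: Phenol O-sulfonylation under biphasic aqueous-base conditions is fast and clean; the triflate protects the phenol for steps 2–4 and makes ring A electron-poor for step 5; no stereocentre is formed.

Step 2
Reactants: 2 5-formyl-2,3-dimethoxyphenyl trifluoromethanesulfonate; 3 (Z)-crotylboronic acid pinacol ester
Product: 5 5-[(1R,2S)-1-hydroxy-2-methylbut-3-en-1-yl]-2,3-dimethoxyphenyl trifluoromethanesulfonate, via pinacol borate ester 4 (not isolated)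
Conditions: 3 (1.3 equiv), (R)-3,3'-bis(2,4,6-triisopropylphenyl)-1,1'-binaphthyl-2,2'-diyl hydrogen phosphate (5 mol%), 4 Å MS, toluene, −30 °C; aq. NaHCO3
Reagents that add atoms: none
Why: Chiral phosphoric acid-catalysed asymmetric crotylboration: the acid binds the boronate oxygen and the formyl hydrogen, the closed chair transition state turns the (Z)-olefin geometry into the syn relationship, and the (R)-acid (as recalled; in any case the antipode that directs Re-face attack) sets C2 (R) and C3 (S) together, with about 94% ee and syn:anti above 20:1 expected for aryl aldehydes.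

Step 3
Reactants: 5 5-[(1R,2S)-1-hydroxy-2-methylbut-3-en-1-yl]-2,3-dimethoxyphenyl trifluoromethanesulfonate
Product: 7 5-[(2R,3S,4S)-5-hydroxy-3,4-dimethyloxolan-2-yl]-2,3-dimethoxyphenyl trifluoromethanesulfonate (both anomers), via kinetic lactol mixture 6 (not isolated)
Conditions: Rh(acac)(CO)2 (2 mol%), Ph2POMe (10 mol%), CO/H2 1:1 (20 bar), 4 Å MS, THF, 40 °C; then 1,8-diazabicyclo[5.4.0]undec-7-ene (0.2 equiv), CH2Cl2, rt
Reagents that add atoms: carbon monoxide, [C-]#[O+]
Why: Directed branched-selective hydroformylation: Ph2POMe exchanges reversibly with the hydroxyl and the bound phosphinite delivers rhodium hydride through a six-membered chelate, so the formyl group ends on the internal alkene carbon and the terminal CH2 becomes the C4 methyl; the hydroxy aldehyde closes to the lactol, and amidine-catalysed enolisation of the open form equilibrates C4 to the isomer with its methyl anti to the cis-disposed C3 methyl and C2 aryl, which sets C4 (S).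

Step 4
Reactants: 7 5-[(2R,3S,4S)-5-hydroxy-3,4-dimethyloxolan-2-yl]-2,3-dimethoxyphenyl trifluoromethanesulfonate; 8 3,4,5-trimethoxyphenylmagnesium bromide
Product: 10 5-[(1R,2S,3S)-1,4-dihydroxy-2,3-dimethyl-4-(3,4,5-trimethoxyphenyl)butyl]-2,3-dimethoxyphenyl trifluoromethanesulfonate (both epimers at the new carbinol), via bis(bromomagnesium) alkoxide 9 (not isolated)
Conditions: 8 (3 equiv), THF, −20 → 0 °C; then H2O
Reagents that add atoms: none
Why: Grignard 1,2-addition to the open hydroxy-aldehyde form of the lactol (the first equivalent deprotonates the lactol); uncatalysed aryl triflates are inert to aryl Grignard reagents at this temperature, and the configuration of the new carbinol does not matter because this carbon is ionised in step 5.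

Step 5
Reactants: 10 5-[(1R,2S,3S)-1,4-dihydroxy-2,3-dimethyl-4-(3,4,5-trimethoxyphenyl)butyl]-2,3-dimethoxyphenyl trifluoromethanesulfonate
Product: 11 5-[(2R,3S,4S,5S)-3,4-dimethyl-5-(3,4,5-trimethoxyphenyl)oxolan-2-yl]-2,3-dimethoxyphenyl trifluoromethanesulfonate
Conditions: CF3SO3H (1 mol%), (CF3)2CHOH/CH2Cl2 1:4, −20 → 0 °C; Et3N quench
Reagents that add atoms: none
Why: Proposed new method: triflate-gated SN1 cycloetherification – in (CF3)2CHOH only the ring-B carbinol should ionise, because the meta-OSO2CF3 group on ring A (σm about +0.56 against +0.12 for OCH3, ρ+ about −5) is estimated to slow ionisation at C2 by roughly two orders of magnitude and also suppresses Friedel–Crafts capture of the cation by ring A; the C2 hydroxyl keeps its R configuration and traps the planar C5 cation anti to the C4 methyl (closure is reversible at C5 only, so both carbinol epimers of 10 converge), setting C5 (S); the closest known reaction type is the acid-mediated SN1 cyclodehydration of 1,4-diarylbutane-1,4-diols, but site selection between two electron-rich secondary benzylic carbinols by a remote sulfonate switch has not been shown.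

Step 6
Reactants: 11 5-[(2R,3S,4S,5S)-3,4-dimethyl-5-(3,4,5-trimethoxyphenyl)oxolan-2-yl]-2,3-dimethoxyphenyl trifluoromethanesulfonate
Product: 13 5-[(2R,3S,4S,5S)-3,4-dimethyl-5-(3,4,5-trimethoxyphenyl)oxolan-2-yl]-2,3-dimethoxyphenol, via potassium phenoxide 12 (not isolated)
Conditions: KOH (5 equiv), 1,4-dioxane/H2O 2:1, 60 °C; then 1 M HCl to pH 5
Reagents that add atoms: none
Why: Hydroxide attacks sulfur of the aryl triflate (sulfonate ester hydrolysis) and releases the phenoxide, while the oxolane and the methyl ethers are inert to aqueous base, so no stereocentre is touched.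

## Compound list

1 | 3-hydroxy-4,5-dimethoxybenzaldehyde | COc1cc(C=O)cc(O)c1OC | starting material
2 | 5-formyl-2,3-dimethoxyphenyl trifluoromethanesulfonate | COc1cc(C=O)cc(OS(=O)(=O)C(F)(F)F)c1OC | intermediate
3 | (Z)-crotylboronic acid pinacol ester, 2-[(2Z)-but-2-en-1-yl]-4,4,5,5-tetramethyl-1,3,2-dioxaborolane | C/C=C\CB1OC(C)(C)C(C)(C)O1 | starting material
4 | 2,3-dimethoxy-5-[(1R,2S)-2-methyl-1-[(4,4,5,5-tetramethyl-1,3,2-dioxaborolan-2-yl)oxy]but-3-en-1-yl]phenyl trifluoromethanesulfonate | COc1cc([C@H](OB2OC(C)(C)C(C)(C)O2)[C@@H](C)C=C)cc(OS(=O)(=O)C(F)(F)F)c1OC | intermediate (not isolated)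
5 | 5-[(1R,2S)-1-hydroxy-2-methylbut-3-en-1-yl]-2,3-dimethoxyphenyl trifluoromethanesulfonate | COc1cc([C@H](O)[C@@H](C)C=C)cc(OS(=O)(=O)C(F)(F)F)c1OC | intermediate
6 | 5-[(2R,3S)-5-hydroxy-3,4-dimethyloxolan-2-yl]-2,3-dimethoxyphenyl trifluoromethanesulfonate, mixture of epimers at the oxolane C4 and C5 | COc1cc([C@@H]2OC(O)C(C)[C@@H]2C)cc(OS(=O)(=O)C(F)(F)F)c1OC | intermediate (not isolated)
7 | 5-[(2R,3S,4S)-5-hydroxy-3,4-dimethyloxolan-2-yl]-2,3-dimethoxyphenyl trifluoromethanesulfonate, both anomers | COc1cc([C@@H]2OC(O)[C@@H](C)[C@@H]2C)cc(OS(=O)(=O)C(F)(F)F)c1OC | intermediate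
8 | 3,4,5-trimethoxyphenylmagnesium bromide | COc1cc([Mg]Br)cc(OC)c1OC | starting material
9 | bis(bromomagnesium) 1,4-dialkoxide of diol 10 | COc1cc([C@H](O[Mg]Br)[C@@H](C)[C@H](C)C(O[Mg]Br)c2cc(OC)c(OC)c(OC)c2)cc(OS(=O)(=O)C(F)(F)F)c1OC | intermediate (not isolated)
10 | 5-[(1R,2S,3S)-1,4-dihydroxy-2,3-dimethyl-4-(3,4,5-trimethoxyphenyl)butyl]-2,3-dimethoxyphenyl trifluoromethanesulfonate, both epimers at butyl C4 | COc1cc([C@H](O)[C@@H](C)[C@H](C)C(O)c2cc(OC)c(OC)c(OC)c2)cc(OS(=O)(=O)C(F)(F)F)c1OC | intermediate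
11 | 5-[(2R,3S,4S,5S)-3,4-dimethyl-5-(3,4,5-trimethoxyphenyl)oxolan-2-yl]-2,3-dimethoxyphenyl trifluoromethanesulfonate | COc1cc([C@@H]2O[C@H](c3cc(OC)c(OC)c(OC)c3)[C@@H](C)[C@@H]2C)cc(OS(=O)(=O)C(F)(F)F)c1OC | intermediate
12 | potassium 5-[(2R,3S,4S,5S)-3,4-dimethyl-5-(3,4,5-trimethoxyphenyl)oxolan-2-yl]-2,3-dimethoxyphenolate | COc1cc([C@@H]2O[C@H](c3cc(OC)c(OC)c(OC)c3)[C@@H](C)[C@@H]2C)cc([O-])c1OC.[K+] | intermediate (not isolated)
13 | 5-[(2R,3S,4S,5S)-3,4-dimethyl-5-(3,4,5-trimethoxyphenyl)oxolan-2-yl]-2,3-dimethoxyphenol | COc1cc([C@@H]2O[C@H](c3cc(OC)c(OC)c(OC)c3)[C@@H](C)[C@@H]2C)cc(O)c1OC | target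

## Step count and risks

Total step count: 6. Longest linear sequence: 6 steps (1 → 13); 3 and 8 are bought.

Steps most likely to fail:

Step 5 (the new step). Risks are incomplete site selection (the C2 epimer, the all-trans isomer, would form through ring-A ionisation), slow drift at C2 on long exposure, and aryltetralin formation.

Step 3. Risks are slow exchange of the hindered benzylic alcohol with the phosphinite, a poor branched-to-linear ratio, and incomplete equilibration at C4. The fallback sets out from 5 and installs the C4 methyl by enolate alkylation instead of CO insertion. Hydroboration–oxidation (9-borabicyclo[3.3.1]nonane, then NaBO3·4H2O) gives the diol 5-[(1R,2S)-1,4-dihydroxy-2-methylbutyl]-2,3-dimethoxyphenyl trifluoromethanesulfonate F2. Oxidative lactonisation with 2,2,6,6-tetramethylpiperidin-1-oxyl and PhI(OAc)2 gives the cis-lactone 2,3-dimethoxy-5-[(2R,3S)-3-methyl-5-oxooxolan-2-yl]phenyl trifluoromethanesulfonate F3. LiN(SiMe3)2 then MeI at −78 °C methylates the enolate on the face opposite the cis methyl/aryl pair to give 5-[(2R,3S,4S)-3,4-dimethyl-5-oxooxolan-2-yl]-2,3-dimethoxyphenyl trifluoromethanesulfonate F4. i-Bu2AlH at −78 °C then comes back to the route at lactol 7.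

Step 2. The risk is an ee or syn:anti ratio below the usual level for this particular aldehyde; every later centre is relayed from C2 and C3. The fallback sets out from 2 and forms the same bond from the alcohol oxidation level through a crotylruthenium instead of a crotylboron species. NaBH4 in MeOH gives the benzyl alcohol 5-(hydroxymethyl)-2,3-dimethoxyphenyl trifluoromethanesulfonate F1. Ruthenium-catalysed transfer-hydrogenative syn-crotylation with butadiene follows, using H2Ru(CO)(PPh3)3, the bisphosphine SEGPHOS and a TADDOL-derived phosphoric acid, antipodes chosen for the (1R,2S) adduct. It comes back to the route at 5.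

Further compounds
F1 | step 2 | 5-(hydroxymethyl)-2,3-dimethoxyphenyl trifluoromethanesulfonate | COc1cc(CO)cc(OS(=O)(=O)C(F)(F)F)c1OC
F2 | step 3 | 5-[(1R,2S)-1,4-dihydroxy-2-methylbutyl]-2,3-dimethoxyphenyl trifluoromethanesulfonate | COc1cc([C@H](O)[C@@H](C)CCO)cc(OS(=O)(=O)C(F)(F)F)c1OC
F3 | step 3 | 2,3-dimethoxy-5-[(2R,3S)-3-methyl-5-oxooxolan-2-yl]phenyl trifluoromethanesulfonate | COc1cc([C@@H]2OC(=O)C[C@@H]2C)cc(OS(=O)(=O)C(F)(F)F)c1OC
F4 | step 3 | 5-[(2R,3S,4S)-3,4-dimethyl-5-oxooxolan-2-yl]-2,3-dimethoxyphenyl trifluoromethanesulfonate | COc1cc([C@@H]2OC(=O)[C@@H](C)[C@@H]2C)cc(OS(=O)(=O)C(F)(F)F)c1OC
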